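The earlier runs and the new flask were computed with constants of no real substance.

Count in turnovers, one turnover being one millimolar of electrophile reacted. It uses one millimolar of nucleophile to make target, and the acid set free binds a second as protonated nucleophile, so a turnover costs two unless the free base catches the acid.

- Friday's: electrophile 32 mM; nucleophile 35.2 mM; free base 9.6 mM; the very flask that is asked about, followed so far
- flask: electrophile 32 mM; nucleophile 35.2 mM; free base 9.60 mM; time 10 d

Friday's run (percent of the electrophile charged)

| time / d | electrophile / % | target / % |
|---|---|---|
| 0.417 | 44.7 | 36.1 |
| 0.625 | 43.5 | 32.9 |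
| 1.04 | 41.1 | 30.3 |
| 1.67 | 38.3 | 29.6 |
| 3.00 | 32.6 | 31.0 |
| 5.00 | 25.7 | 32.9 |

(readings scatter by 0.3 percentage points)

- part of the electrophile that has reacted at 10 d
- share of the unused nucleophile that is free and not bound as protonated nucleophile, at 10 d

The nucleophile charge over twice the electrophile charge gives 55.0% of the electrophile, the burst ceiling; nucleophile is the limiting reagent of this burst. At 0.417 d the flask has reacted 55.3%, about at the ceiling and less than the 70.0% expected if the free base caught acid.

Past the ceiling the electrophile falls at 0.119 /d. Carried from 5.00 d to 10 d, that leaves 14.2%, so you commit to c = 85.8%.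

The weak link is fr. During the burst the free nucleophile averages about 17.6 mM, at a pace of at least 1.93 /d from the first reading. The tail is slower, and about as much nucleophile stands bound past the ceiling. Granting the whole tail to free nucleophile and taking the burst pace at its lower limit makes your estimate an upper one: fr is no higher than about 6.16%.

The forecast gives c = 85% (82.5% to 87%) and fr = 15% (2% to 45%), reasoning “The base absorbs 30%, leaving about 55% to protonate nucleophile”. Your upper estimate of fr is lower than the forecast's value.

The flask gives c = 85.9% and fr = 0.754%.

    electrophile + nucleophile → acid set free + target (k = 15.0 /M/h)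
    nucleophile + acid set free ⇌ protonated nucleophile, settled at all times (K = 1.10 × 10⁵ /M)
    acid set free + free base ⇌ salt of the base (K = 270 /M, k = 9.50 /M/h)
    free base + target → over-reaction product (k = 8.70 /M/h)
    electrophile + acid set free → side product (k = 2.70 /M/h)

At 1.00 d the flask holds 0.158 mM of salt of the base and 26.6% over-reaction product, with 41.5% electrophile left, so it has reacted 58.5% against the ceiling of 55.0%. The neighbour charged with 8.0 mM of electrophile has a ceiling of 220%, so its electrophile goes first, to 0%. Two per turnover then leaves 19.2 mM free out of 27.2 mM unused, a share of 70.6%. That neighbour gives fr = 70.6%.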